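## The problem

Methylarzanol (17) consists of two flat, fully substituted rings joined by a single methylene group, which links C3 of a 6-ethyl-2-methoxy-5-methyl-4H-pyran-4-one to C1' of an acetylphloroglucinol (numbered from the bridge carbon: hydroxyls on C2', C4' and C6', prenyl on C3', acetyl on C5'). The target has no stereocentre, so the task is one of connectivity and regiochemistry only; the single stereocentre that appears on the way is racemic and is erased on aromatization. The bridge is unsymmetrical and both rings are carbon nucleophiles of the same kind, so joining two finished rings with a one-carbon electrophile invites the symmetrical dimers. The heterocycle must be the 2-methoxy-4-pyranone and not the isomeric 4-methoxy-2-pyranone; it is a vinylogous carbonate that strong aqueous acid or hot hydroxide will cleave, and the CH2 of its 6-ethyl group is vinylogously acidic, so amide bases metalate it. The arene carries three different carbon substituents in fixed order, and its phenoxides are ambident (carbon versus oxygen) and prone to over-alkylation. A prenyl group ortho to a phenol closes to a chroman under acid, which speaks against a late Friedel–Crafts acetylation. The enabling feature is that ring C1'–C6' has oxygen on alternate carbons plus a C-acetyl group: it is a folded acetate tetraketide, a methyl 3,5,7-trioxooctanoate in which chain C1 becomes C6', C2 becomes C1' and C6 becomes C5'. Bond C5'–C6' can therefore be made by an intramolecular Claisen condensation of a chain whose C2 already carries the pyranonylmethyl group.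

## Retrosynthesis

**17 to 15 and 16.** The C3'–CH2 bond of the prenyl group is cut first, giving the acylphloroglucinol 15 and prenyl bromide (16). In 15 the position C3' is the only unsubstituted ring carbon, so the site of C-alkylation is not in question. Carrying the prenyl group through the chain chemistry would expose the alkene to every earlier reagent and would put a substituent on the carbon that must stay free for enolization. The forward step must favour carbon over oxygen and stop after one alkylation.

**15 to 14.** The bond between the acetyl-bearing carbon C5' and the hydroxyl-bearing carbon C6' is cut, which unfolds the arene to the triketo ester 14. Against the neighbouring cut, the bridge between two finished rings, this disconnection never asks two nucleophiles to share one electrophile. It also delivers the acetyl group as the tail of the chain instead of by Friedel–Crafts chemistry. The precursor is acyclic and is assembled from small pieces. The forward reaction must fold the chain in the Claisen sense (C6 onto C1) and not in an aldol sense, under conditions that the methoxypyranone tolerates.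

**14 to 12 and 11.** The chain is cut at C3–C4, between the malonyl half-ester chloride 12 and the bis-silyl dienol ether 11, which supplies C4–C8 as a latent pentane-2,4-dione. The obvious neighbour is to build the chain by enolate and dianion acylations on a pyranonyl ester. That would need amide bases after the 2-methoxy-4-pyranone is in place, and these metalate the CH2 of the 6-ethyl group. Acylation of 11 by an acid chloride needs no base and gives the chain at the correct oxidation level: the first product is the mono-silyl enol ether 13, which aqueous work-up hydrolyses to 14, so no acid deprotection is required either. The chloride 12 is made in the flask from the half-ester 9. The forward reaction must acylate the terminal carbon of 11 and leave the acidic malonyl hydrogen alone.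

**9 to 8 to 7.** Two functional-group changes lead back to the malonate 7. The half-ester 9 comes from the diester 8 by hydrolysis of one of two equivalent esters. The 2-methoxy-4-pyranone 8 comes from the 4-hydroxy-2-pyranone 7 by O-methylation at the lactone carbonyl oxygen. Methylating before any ketone is present avoids ambiguity between pyranone oxygen and chain enol oxygens. It also prevents ring closure of the 4-hydroxyl group onto a chain ketone.

**7 to 4 and 6.** The bridge bond CH2–C3 is cut between the 4-hydroxy-2-pyranone 4 and dimethyl methylidenemalonate (6), itself the one-carbon Knoevenagel product of dimethyl malonate (5). The bridge carbon comes already attached to the malonate, so the pyranone cannot dimerize through it. A plain acrylate acceptor would be simpler, but it would leave the second carbonyl on C2 to be introduced later by enolate chemistry. The forward step is a Michael addition of a vinylogous acid to a very electrophilic alkene and must stop after one addition.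

**4 to 2 and 3; 11 from 10.** The pyranone 4 is cut at C4–C5 and O1–C2 into the silyl enol ether 2 of pentan-3-one (1) and malonyl dichloride (3). The ketone is symmetrical, so the ethyl and methyl groups are placed without any regiochemical issue. The dienol ether 11 is one silylation away from the commercial mono-silyl enol ether 10.

## Roads not taken

**Alternative 1:** The pyranone is cut at C3–C4 and O1–C2. In the forward direction, thermolysis of the dioxinone 6-ethyl-2,2,5-trimethyl-4H-1,3-dioxin-4-one A2 would release an acylketene by cycloreversion. This heterodiene, once set free from A2, would add across the silyl ketene acetal tert-butyl({1-methoxy-3-[2,4,6-tris(benzyloxy)phenyl]prop-1-en-1-yl}oxy)dimethylsilane A3. Loss of the silyloxy group would give 6-ethyl-2-methoxy-5-methyl-3-[2,4,6-tris(benzyloxy)benzyl]-4H-pyran-4-one A1.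

- Merits: the 2-methoxy-4-pyranone is formed directly with its methoxy group in place, so the ambident O-methylation is avoided. The bridge carbon is simply the α-carbon of the ester behind A3, and the two halves A2 and A3 are joined convergently.
- Weak points: A1 carries a bare, symmetrical phloroglucinol ring. After debenzylation, both the acetyl and the prenyl group must be installed by electrophilic substitution on a triphenol. The acetylation needs Lewis or protic acid, which endangers the methoxypyranone and competes with O-acylation. The ketene acetal A3 is hindered by two ortho benzyloxy groups, and elimination of the methoxy instead of the silyloxy group would lead to the wrong pyranone tautomer series.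
- Comparison: in convergence, and in removing the O-methylation question, this road is better than the chosen one. The chosen plan sets against it that the acetyl group is written into the chain and that only one mild C-alkylation remains on the finished arene.

**Alternative 2:** The heterocycle is cut at C4–C5 and O1–C2 at the 4-hydroxy-2-pyranone stage. In the forward direction, the silyl enol ether 2 would be C-acylated and then O-acylated by 2-{[2,4,6-tris(benzyloxy)phenyl]methyl}propanedioyl dichloride A5. This would give 6-ethyl-4-hydroxy-5-methyl-3-[2,4,6-tris(benzyloxy)benzyl]-2H-pyran-2-one A4.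

- Merits: the annulation that gives A4 is the same as step 2 of the chosen route, with the bridge set earlier by a simple malonate benzylation. It is probably the shortest way to the complete carbon skeleton of both rings.
- Weak points: a substituted malonyl dichloride is more hindered and loses hydrogen chloride to a ketene more easily than the parent, and A5 must be made in the presence of three acid-sensitive benzyl ethers on an electron-rich ring. As in Alternative 1, the end-game from A4 needs O-methylation, debenzylation and then a Friedel–Crafts acetylation next to the acid-labile methoxypyranone, before the prenylation.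
- Comparison: in step economy up to the bridged skeleton A4 this road is as good as or better than the chosen one. The chosen plan sets against it an end-game without any electrophilic acylation, and an arene whose substitution pattern is fixed by the chain.

**Alternative 3:** The arene is cut at two ring bonds in the sense of a Danheiser benzannulation. Heating 2-[(6-ethyl-2-methoxy-5-methyl-4-oxo-4H-pyran-3-yl)methyl]-3-[(triisopropylsilyl)oxy]cyclobut-2-en-1-one A7 would open it to a vinylketene. This would add to the siloxyalkyne triisopropyl[(5-methylhex-4-en-1-yn-1-yl)oxy]silane A8. Four-electron opening and six-electron closure would then give 6-ethyl-3-{[4-hydroxy-3-(3-methylbut-2-enyl)-2,6-bis(triisopropylsilyloxy)phenyl]methyl}-2-methoxy-5-methyl-4H-pyran-4-one A6.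

- Merits: the prenyl group enters as the alkyne substituent of A8, so its position is fixed and the C-versus-O prenylation problem does not arise. The three oxygens emerge differentiated in A6.
- Weak points: A7 is an enol ether of a 2-substituted cyclobutane-1,3-dione and A8 is a siloxyalkyne. Both are laborious and sensitive to make. The acetyl group is still missing in A6 and would have to be introduced by acid-mediated acylation on a ring that now carries an ortho-prenyl phenol, which is the situation in which chroman formation occurs.
- Comparison: on the prenyl question, the weakest point of the chosen plan, this road is clearly better. The chosen plan sets against it cheap building blocks, an acetyl group that needs no separate step, and a last alkylation that has only one ring carbon to choose from.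

Key step: step 9

## Route

Remarks on the chemistry: compounds 9, 12, 13 and 14 are racemic at the malonyl carbon, and that centre disappears in step 9; compound 14 is drawn in its all-keto form but will exist as a mixture of enol tautomers; compounds 10 and 16 are taken as commercial.

Step 1
Reactants: 1 pentan-3-one
Product: 2 3-[(trimethylsilyl)oxy]pent-2-ene (E/Z mixture, geometry of no consequence)
Conditions: Me3SiOTf, Et3N, CH2Cl2, 0 °C; distillation
Reagents that add atoms: trimethylsilyl trifluoromethanesulfonate, C[Si](C)(C)OS(=O)(=O)C(F)(F)F
Why: Soft enolization and O-silylation of a simple ketone with a silyl triflate and a tertiary amine; the ketone is symmetrical, so only one regioisomer can form and both alkene isomers lead to the same pyranone.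

Step 2
Reactants: 2 3-[(trimethylsilyl)oxy]pent-2-ene; 3 malonyl dichloride
Product: 4 6-ethyl-4-hydroxy-5-methyl-2H-pyran-2-one
Conditions: Et2O, −78 °C → rt
Reagents that add atoms: none
Why: Known annulation of silyl enol ethers with malonyl dichloride: C-acylation at the enol ether carbon is followed by acylation of the new enol oxygen by the second acid chloride (six-membered lactone closure), and enolization gives the 4-hydroxy-2-pyranone; no base is needed.

Step 3
Reactants: 5 dimethyl malonate
Product: 6 dimethyl 2-methylidenepropanedioate
Conditions: paraformaldehyde, Cu(OAc)2 (cat.), KOAc (cat.), AcOH, 100 °C; then distillation under reduced pressure, used fresh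
Reagents that add atoms: formaldehyde (as paraformaldehyde), C=O
Why: Knoevenagel condensation of a malonate with formaldehyde under acetate catalysis, a standard preparation of methylidenemalonates; distillation cracks oligomers and delivers the monomer.

Step 4
Reactants: 4 6-ethyl-4-hydroxy-5-methyl-2H-pyran-2-one; 6 dimethyl 2-methylidenepropanedioate
Product: 7 dimethyl 2-[(6-ethyl-4-hydroxy-5-methyl-2-oxo-2H-pyran-3-yl)methyl]propanedioate
Conditions: Et3N (cat.), CH2Cl2, 0 °C → rt; 6 added slowly to a slight excess of 4
Reagents that add atoms: none
Why: Michael addition of C3 of a 4-hydroxy-2-pyranone (a vinylogous acid) to a doubly activated methylene acceptor; the acidic pyranone protonates each malonate anion as it forms, which stops chain growth, and O-adducts revert so that the C-adduct accumulates.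

Step 5
Reactants: 7 dimethyl 2-[(6-ethyl-4-hydroxy-5-methyl-2-oxo-2H-pyran-3-yl)methyl]propanedioate
Product: 8 dimethyl 2-[(6-ethyl-2-methoxy-5-methyl-4-oxo-4H-pyran-3-yl)methyl]propanedioate
Conditions: MeOTf, CH2Cl2, rt; then aq. NaHCO3
Reagents that add atoms: methyl trifluoromethanesulfonate, COS(=O)(=O)C(F)(F)F
Why: O-Methylation of neutral 4-hydroxy-2-pyranones with a hard methylating agent takes place at the lactone carbonyl oxygen, and loss of the hydroxyl proton then gives the 2-methoxy-4-pyranone and not the 4-methoxy-2-pyranone; the malonate is inert without base.

Step 6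
Reactants: 8 dimethyl 2-[(6-ethyl-2-methoxy-5-methyl-4-oxo-4H-pyran-3-yl)methyl]propanedioate
Product: 9 (2RS)-2-[(6-ethyl-2-methoxy-5-methyl-4-oxo-4H-pyran-3-yl)methyl]-3-methoxy-3-oxopropanoic acid
Conditions: KOH (1.0 equiv), THF/H2O, 0 °C; then 1 M HCl to pH 3 at 0 °C
Reagents that add atoms: potassium hydroxide, [K+].[OH-]
Why: Selective monohydrolysis of a symmetrical malonate diester with one equivalent of cold aqueous alkali stops at the half-ester because the carboxylate deactivates the second ester; low temperature and stoichiometric base spare the methoxypyranone, cold acidification avoids decarboxylation, and the new centre is racemic and temporary.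

Step 7
Reactants: 10 4-[(trimethylsilyl)oxy]pent-3-en-2-one
Product: 11 2,4-bis[(trimethylsilyl)oxy]penta-1,3-diene
Conditions: LiN(i-Pr)2, THF, −78 °C; Me3SiCl, −78 °C → rt; non-aqueous work-up
Reagents that add atoms: chlorotrimethylsilane, C[Si](C)(C)Cl
Why: Kinetic deprotonation of the methyl ketone and O-silylation, the standard preparation of 1,3-bis(silyl enol ethers) from β-diketone mono-silyl ethers.

Step 8
Reactants: 9 (2RS)-2-[(6-ethyl-2-methoxy-5-methyl-4-oxo-4H-pyran-3-yl)methyl]-3-methoxy-3-oxopropanoic acid; 11 2,4-bis[(trimethylsilyl)oxy]penta-1,3-diene
Product: 14 methyl (2RS)-2-[(6-ethyl-2-methoxy-5-methyl-4-oxo-4H-pyran-3-yl)methyl]-3,5,7-trioxooctanoate, via malonyl half-ester chloride 12 (not isolated), via 7-silyloxy enone 13 (not isolated)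
Conditions: 1-chloro-N,N,2-trimethylprop-1-en-1-amine, CH2Cl2, 0 °C → rt; then 11, CH2Cl2, −78 → 20 °C; aq. NaHCO3 work-up
Reagents that add atoms: none
Why: Neutral conversion of the acid into its chloride with an α-chloroenamine, then Mukaiyama-type C-acylation of a 1,3-bis(silyl enol ether) at its terminal carbon, a known route to 1,3,5-tricarbonyl compounds; no base is present, so neither the CH2 of the 6-ethyl group nor the malonyl hydrogen is deprotonated, and aqueous work-up cleaves the remaining silyl enol ether to free the triketone without an acid deprotection.

Step 9
Reactants: 14 methyl (2RS)-2-[(6-ethyl-2-methoxy-5-methyl-4-oxo-4H-pyran-3-yl)methyl]-3,5,7-trioxooctanoate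
Product: 15 3-[(3-acetyl-2,4,6-trihydroxyphenyl)methyl]-6-ethyl-2-methoxy-5-methyl-4H-pyran-4-one
Conditions: Mg(OMe)2 (excess), MeOH, rt → 60 °C; then cold 0.5 M HCl to pH 4
Reagents that add atoms: none
Why: Mg(OMe)2 converts 14 into a magnesium-chelated polyenolate in which the carbon C6 of the 5,7-diketonate is the nucleophile; it adds to the ester carbonyl C1, methoxide leaves, and the ring tautomerizes at once to the arene with loss of the hydrogen on C2, which is the known base-mediated Claisen folding of 3,5,7-triketo esters to acylphloroglucinols. The six-membered carbocycle closes in the 6-exo-trig mode (enolate carbon onto an ester C=O that stays outside the ring). No stereocentre is formed, and the racemic centre C2 of 14 becomes the sp2 carbon C1'. The selectivity needed is Claisen folding (C6 to C1) over aldol folding: closure of C2 onto the C7 ketone gives an aldol with a quaternary C2 that cannot dehydrate to an arene and therefore reverts, while closure of the methyl carbon C8 onto C3 is disfavoured because C8 is the least acidic carbon and C3 is a chelated, hindered carbonyl. Chelation also holds the 1,3-dicarbonyl units as stable enolates, which suppresses retro-Claisen cleavage by methoxide. Methanol and methoxide are chosen so that exchange at the methyl ester and at C2 of the methoxypyranone is degenerate, and the base is too weak to metalate the 6-ethyl group. Aromatization makes the closure irreversible.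

Step 10
Reactants: 15 3-[(3-acetyl-2,4,6-trihydroxyphenyl)methyl]-6-ethyl-2-methoxy-5-methyl-4H-pyran-4-one; 16 prenyl bromide (1-bromo-3-methylbut-2-ene)
Product: 17 methylarzanol, 3-{[3-acetyl-2,4,6-trihydroxy-5-(3-methylbut-2-en-1-yl)phenyl]methyl}-6-ethyl-2-methoxy-5-methyl-4H-pyran-4-one
Conditions: DBU, 16 (1.05 equiv), THF, 0 °C → rt
Reagents that add atoms: none
Why: C-Alkylation of an acylphloroglucinol phenoxide with an allylic bromide, the usual way to C-prenyl acylphloroglucinols; C3' is the only unsubstituted ring carbon and lies ortho to two oxygens and para to the third, one equivalent of bromide limits a second alkylation, and no acid is present that could close a chroman.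

## Compound list

1 | pentan-3-one | CCC(=O)CC | starting material
2 | 3-[(trimethylsilyl)oxy]pent-2-ene (E/Z mixture) | CC=C(CC)O[Si](C)(C)C | intermediate
3 | malonyl dichloride | O=C(Cl)CC(=O)Cl | starting material
4 | 6-ethyl-4-hydroxy-5-methyl-2H-pyran-2-one | CCc1oc(=O)cc(O)c1C | intermediate
5 | dimethyl malonate | COC(=O)CC(=O)OC | starting material
6 | dimethyl 2-methylidenepropanedioate | C=C(C(=O)OC)C(=O)OC | intermediate
7 | dimethyl 2-[(6-ethyl-4-hydroxy-5-methyl-2-oxo-2H-pyran-3-yl)methyl]propanedioate | CCc1oc(=O)c(CC(C(=O)OC)C(=O)OC)c(O)c1C | intermediate
8 | dimethyl 2-[(6-ethyl-2-methoxy-5-methyl-4-oxo-4H-pyran-3-yl)methyl]propanedioate | CCc1oc(OC)c(CC(C(=O)OC)C(=O)OC)c(=O)c1C | intermediate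
9 | (2RS)-2-[(6-ethyl-2-methoxy-5-methyl-4-oxo-4H-pyran-3-yl)methyl]-3-methoxy-3-oxopropanoic acid (racemic) | CCc1oc(OC)c(CC(C(=O)O)C(=O)OC)c(=O)c1C | intermediate
10 | 4-[(trimethylsilyl)oxy]pent-3-en-2-one (alkene geometry as supplied, of no consequence) | CC(=O)C=C(C)O[Si](C)(C)C | starting material
11 | 2,4-bis[(trimethylsilyl)oxy]penta-1,3-diene (geometry at C3=C4 of no consequence) | C=C(O[Si](C)(C)C)C=C(C)O[Si](C)(C)C | intermediate
12 | methyl (2RS)-2-(chlorocarbonyl)-3-(6-ethyl-2-methoxy-5-methyl-4-oxo-4H-pyran-3-yl)propanoate (racemic, not isolated) | CCc1oc(OC)c(CC(C(=O)Cl)C(=O)OC)c(=O)c1C | intermediate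
13 | methyl (2RS)-2-[(6-ethyl-2-methoxy-5-methyl-4-oxo-4H-pyran-3-yl)methyl]-3,5-dioxo-7-[(trimethylsilyl)oxy]oct-6-enoate (racemic, alkene geometry of no consequence, not isolated) | CCc1oc(OC)c(CC(C(=O)OC)C(=O)CC(=O)C=C(C)O[Si](C)(C)C)c(=O)c1C | intermediate
14 | methyl (2RS)-2-[(6-ethyl-2-methoxy-5-methyl-4-oxo-4H-pyran-3-yl)methyl]-3,5,7-trioxooctanoate (racemic, keto form drawn) | CCc1oc(OC)c(CC(C(=O)OC)C(=O)CC(=O)CC(C)=O)c(=O)c1C | intermediate
15 | 3-[(3-acetyl-2,4,6-trihydroxyphenyl)methyl]-6-ethyl-2-methoxy-5-methyl-4H-pyran-4-one | CCc1oc(OC)c(Cc2c(O)cc(O)c(C(C)=O)c2O)c(=O)c1C | intermediate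
16 | prenyl bromide (1-bromo-3-methylbut-2-ene) | CC(C)=CCBr | starting material
17 | methylarzanol, 3-{[3-acetyl-2,4,6-trihydroxy-5-(3-methylbut-2-en-1-yl)phenyl]methyl}-6-ethyl-2-methoxy-5-methyl-4H-pyran-4-one (no stereocentre) | CCc1oc(OC)c(Cc2c(O)c(CC=C(C)C)c(O)c(C(C)=O)c2O)c(=O)c1C | target

## Step count and least certain steps

Total step count: 10. Longest linear sequence: 8 steps (steps 1, 2, 4, 5, 6, 8, 9 and 10). Steps 3 and 7 prepare the two side reagents.

**Step 9 (key step).** The chain may fold the wrong way. Aldol closure from the terminal methyl carbon onto the C3 carbonyl followed by dehydration, closure through oxygen to a pyranone, or cleavage of a 1,3-dicarbonyl unit by methoxide are all open to the same polyenolate, and only chelation and relative acidity separate them from the Claisen channel.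

Fallback: the chain folding is given up and the arene is brought in ready-made, setting out from 4. A Mannich reaction of 4 with N,N-dimethylmethyleneiminium iodide should give 3-[(dimethylamino)methyl]-6-ethyl-4-hydroxy-5-methyl-2H-pyran-2-one F1. Heating F1 with commercial 2,4,6-trihydroxyacetophenone should join the two rings by elimination–addition, with loss of the amine, to give 3-[(3-acetyl-2,4,6-trihydroxyphenyl)methyl]-6-ethyl-4-hydroxy-5-methyl-2H-pyran-2-one F2. O-Methylation of F2 at the lactone carbonyl with MeOTf, as in step 5 (phenols are inert without base), returns to the route at 15.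

**Step 8.** The half-ester chloride may lose hydrogen chloride to a ketene that condenses with itself, or the dienol ether may be acylated at oxygen or at its central carbon. The acid chloride has an acidic α-hydrogen and the nucleophile is ambident. Reversible acylation of the pyranone carbonyl oxygen by the neighbouring acid chloride may also slow the reaction.

Fallback: classical enolate chemistry with excess base, setting out from 9. Gentle heating should decarboxylate 9 to methyl 3-(6-ethyl-2-methoxy-5-methyl-4-oxo-4H-pyran-3-yl)propanoate F3. Treatment with LiN(i-Pr)2 in excess, so that both the ester and the 6-ethyl group are metalated and the more basic ester enolate reacts, followed by N-methoxy-N-methylacetamide, should give methyl 2-[(6-ethyl-2-methoxy-5-methyl-4-oxo-4H-pyran-3-yl)methyl]-3-oxobutanoate F4. The polyanion of F4 (excess LiN(i-Pr)2) should be acylated at the terminal methyl carbon by N-methoxy-N-methyl-2-(2-methyl-1,3-dioxolan-2-yl)acetamide to give methyl 2-[(6-ethyl-2-methoxy-5-methyl-4-oxo-4H-pyran-3-yl)methyl]-6-(2-methyl-1,3-dioxolan-2-yl)-3,5-dioxohexanoate F5. Removal of the ketal with pyridinium p-toluenesulfonate in aqueous acetone returns to the route at 14.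

**Step 4.** The methylidenemalonate may oligomerize anionically, or the product malonate may add to a second molecule of acceptor, because 6 is an exceptionally reactive Michael acceptor.

Fallback: the acceptor is released slowly from a stable precursor, setting out from 5. A Mannich reaction of 5 with N,N-dimethylmethyleneiminium iodide should give dimethyl 2-[(dimethylamino)methyl]propanedioate F6. Warming F6 with 4 in acetonitrile should generate 6 at low stationary concentration by loss of the amine, with capture by the pyranone, returning to the route at 7.

**Step 10.** Alkylation may occur at oxygen instead of carbon, or a second alkylation may take place at an already substituted ring carbon with loss of aromaticity. The phenoxide is ambident and carries three oxygens.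

Fallback: the prenyl group is delivered through oxygen and a sigmatropic shift, setting out from 15. The hydroxyl para to the acetyl group (on C2', not hydrogen-bonded to the ketone and next to the free carbon) should be alkylated with 3-chloro-3-methylbut-1-yne (DBU, CuCl2 cat., MeCN, 0 °C). This gives 3-({3-acetyl-2,4-dihydroxy-6-[(2-methylbut-3-yn-2-yl)oxy]phenyl}methyl)-6-ethyl-2-methoxy-5-methyl-4H-pyran-4-one F7. Semihydrogenation (H2, Pd/CaCO3 poisoned with Pb(OAc)2, quinoline) should give 3-({3-acetyl-2,4-dihydroxy-6-[(2-methylbut-3-en-2-yl)oxy]phenyl}methyl)-6-ethyl-2-methoxy-5-methyl-4H-pyran-4-one F8. Heating F8 in toluene should bring about the aromatic Claisen rearrangement to the only free ortho carbon, returning to the route at 17.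

## Further compounds

F1 | step 9 | 3-[(dimethylamino)methyl]-6-ethyl-4-hydroxy-5-methyl-2H-pyran-2-one | CCc1oc(=O)c(CN(C)C)c(O)c1C
F2 | step 9 | 3-[(3-acetyl-2,4,6-trihydroxyphenyl)methyl]-6-ethyl-4-hydroxy-5-methyl-2H-pyran-2-one | CCc1oc(=O)c(Cc2c(O)cc(O)c(C(C)=O)c2O)c(O)c1C
F3 | step 8 | methyl 3-(6-ethyl-2-methoxy-5-methyl-4-oxo-4H-pyran-3-yl)propanoate | CCc1oc(OC)c(CCC(=O)OC)c(=O)c1C
F4 | step 8 | methyl 2-[(6-ethyl-2-methoxy-5-methyl-4-oxo-4H-pyran-3-yl)methyl]-3-oxobutanoate (racemic) | CCc1oc(OC)c(CC(C(=O)OC)C(C)=O)c(=O)c1C
F5 | step 8 | methyl 2-[(6-ethyl-2-methoxy-5-methyl-4-oxo-4H-pyran-3-yl)methyl]-6-(2-methyl-1,3-dioxolan-2-yl)-3,5-dioxohexanoate (racemic) | CCc1oc(OC)c(CC(C(=O)OC)C(=O)CC(=O)CC2(C)OCCO2)c(=O)c1C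
F6 | step 4 | dimethyl 2-[(dimethylamino)methyl]propanedioate | CN(C)CC(C(=O)OC)C(=O)OC
F7 | step 10 | 3-({3-acetyl-2,4-dihydroxy-6-[(2-methylbut-3-yn-2-yl)oxy]phenyl}methyl)-6-ethyl-2-methoxy-5-methyl-4H-pyran-4-one | CCc1oc(OC)c(Cc2c(OC(C)(C)C#C)cc(O)c(C(C)=O)c2O)c(=O)c1C
F8 | step 10 | 3-({3-acetyl-2,4-dihydroxy-6-[(2-methylbut-3-en-2-yl)oxy]phenyl}methyl)-6-ethyl-2-methoxy-5-methyl-4H-pyran-4-one | CCc1oc(OC)c(Cc2c(OC(C)(C)C=C)cc(O)c(C(C)=O)c2O)c(=O)c1C
A1 | alternative 1 | 6-ethyl-2-methoxy-5-methyl-3-[2,4,6-tris(benzyloxy)benzyl]-4H-pyran-4-one | CCc1oc(OC)c(Cc2c(OCc3ccccc3)cc(OCc3ccccc3)cc2OCc2ccccc2)c(=O)c1C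
A2 | alternative 1 | 6-ethyl-2,2,5-trimethyl-4H-1,3-dioxin-4-one | CCC1=C(C)C(=O)OC(C)(C)O1
A3 | alternative 1 | tert-butyl({1-methoxy-3-[2,4,6-tris(benzyloxy)phenyl]prop-1-en-1-yl}oxy)dimethylsilane | COC(O[Si](C)(C)C(C)(C)C)=CCc1c(OCc2ccccc2)cc(OCc2ccccc2)cc1OCc1ccccc1
A4 | alternative 2 | 6-ethyl-4-hydroxy-5-methyl-3-[2,4,6-tris(benzyloxy)benzyl]-2H-pyran-2-one | CCc1oc(=O)c(Cc2c(OCc3ccccc3)cc(OCc3ccccc3)cc2OCc2ccccc2)c(O)c1C
A5 | alternative 2 | 2-{[2,4,6-tris(benzyloxy)phenyl]methyl}propanedioyl dichloride | O=C(Cl)C(Cc1c(OCc2ccccc2)cc(OCc2ccccc2)cc1OCc1ccccc1)C(=O)Cl
A6 | alternative 3 | 6-ethyl-3-{[4-hydroxy-3-(3-methylbut-2-enyl)-2,6-bis(triisopropylsilyloxy)phenyl]methyl}-2-methoxy-5-methyl-4H-pyran-4-one | Oc1cc(O[Si](C(C)C)(C(C)C)C(C)C)c(Cc2c(OC)oc(CC)c(C)c2=O)c(O[Si](C(C)C)(C(C)C)C(C)C)c1CC=C(C)C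
A7 | alternative 3 | 2-[(6-ethyl-2-methoxy-5-methyl-4-oxo-4H-pyran-3-yl)methyl]-3-[(triisopropylsilyl)oxy]cyclobut-2-en-1-one | CCc1oc(OC)c(CC2=C(O[Si](C(C)C)(C(C)C)C(C)C)CC2=O)c(=O)c1C
A8 | alternative 3 | triisopropyl[(5-methylhex-4-en-1-yn-1-yl)oxy]silane | CC(C)=CCC#CO[Si](C(C)C)(C(C)C)C(C)C
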